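The earlier runs and the new flask were computed for substances that don't exist; the scatter is artificial.

1. Wednesday's readings flatten near 73.0%. I assume its living ends die on transfer agent, whose charge far exceeds the initiator charge, so the death is pseudo-first-order.

| flask | free monomer | transfer agent | initiator | temperature | remark | time |
|---|---|---|---|---|---|---|
| Wednesday's | 28 mM | 6 mM | 1 mol% | 12 °C | run made earlier |  |
| Tuesday's | 44 mM | 6 mM | 1 mol% | 40 °C | run made earlier |  |
| alder | 20 mM | 6.00 mM | 1 mol% | 25 °C |  | 2.0 min |
| cedar | 20 mM | 6.00 mM | 1 mol% | 50 °C |  | 2.0 min |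
| oak | 20 mM | 6.00 mM | 1 mol% | 0 °C |  | 2.0 min |
- Wednesday's (time / min: monomer in chains / %): 0.333: 25.7; 0.667: 45.6; 1.00: 57.6; 1.50: 64.7; 2.50: 71.0; 3.00: 71.1; 4.00: 73.0
- Tuesday's (time / s: monomer in chains / %): 10.0: 59.0; 15.0: 66.7; 25.0: 75.0; 40.0: 80.1; 60.0: 80.3

(readings scatter by 0.5 percentage points)
- the flask with the highest amount of monomer in chains, in percent of the free monomer charged ("all alike" if they lie within 1.5 percentage points) (alder / cedar / oak / all alike)
- final monomer in chains, as a percentage of the free monomer charged, in alder
- final monomer in chains, as a percentage of the free monomer charged, in cedar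
- final monomer in chains, as a percentage of the free monomer charged, in oak
- a reading or a percentage of monomer in chains counts all its forms, free or not

2. I follow one living end: at each fork it adds free monomer or dies. Taking the free monomer left as the charge less the last reading, I call the log of free monomer charged over free monomer left the reach, which reads 1.31 on Wednesday. Dividing it by initiator over transfer agent gives the odds of adding against dying at equal concentrations, 28.1. Tuesday's reading gives 1.62 and odds of 22.2.

3. Alder, cedar and oak share an initiator over transfer agent of 0.0333. I give alder the mean odds, for a reach of 0.837 and a plateau of 56.7%. Cedar takes Tuesday's odds, so its plateau is 52.2%. Oak takes Wednesday's odds, for a reach of 0.935. I assume alder and cedar have reached these plateaus by 2.0 min.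

4. Turned round: oak passes alder if it has spent 89.5% of its reach by 2.0 min, which needs a death rate of 1.13 min⁻¹. The closing gaps in reach give 1.14 min⁻¹ on Wednesday and 4.49 min⁻¹ on Tuesday.

5. Extrapolated to oak's temperature, the rate is 0.632 min⁻¹, lower than needed. I reckon oak at 48.9%, so I commit to alder.

6. The forecast says alder, with 64.5%, 64% and 47%, on the ground that “K is therefore almost independent of temperature”.

7. The flasks give alder: alder 50.3%, cedar 46.9%, oak 45.6%.

    monomer in chains ⇌ isomer of the product (K = 1.20, k = 0.0130 s⁻¹, Ea = 86.0 kJ mol⁻¹, ΔH = −15.0 kJ mol⁻¹)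
    initiator + monomer in chains → spent initiator (k = 2.40 L mol⁻¹ s⁻¹, Ea = 38.0 kJ mol⁻¹)
    living end + transfer agent → dead chain (kL = 5.90 L mol⁻¹ s⁻¹, Ea = 41.0 kJ mol⁻¹)
    free monomer + living end → monomer in chains + living end, rate k4*[living end]*[free monomer] (k = 170 L mol⁻¹ s⁻¹, Ea = 36.0 kJ mol⁻¹)
    crystals ⇌ monomer in chains, rate k5*(cs5 - [monomer in chains]) while solid is left; crystals form when [monomer in chains] > cs5 (solubility = 2.60 mM, k = 2.20 s⁻¹)
    free monomer + initiator → living end + monomer in chains (k = 11.0 L mol⁻¹ s⁻¹, Ea = 38.0 kJ mol⁻¹)
    (constants at 25 °C)

8. The order is the one I reckoned, though alder lies 6.4 percentage points below my figure. For oak I reckoned 51.1% free monomer left, and it holds 53.6%. The neighbour is oak with 15 mM of transfer agent. Its death rate scales to 1.58 min⁻¹ and its reach falls to 0.374, so I reckon 30.1% monomer in chains, and that flask gives 32.0%.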